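**Retrosynthetic overview**

1. Numbering: carbocycle C1 (lactone O–CH), C2 (CH bearing C11), C3 (CHOH), C4 (C=O), C5 (CHMe), C6–C8 (CH2), C9 (C(Me)OH), C10 (CH–O-isobutyryl); lactone ring O–C1–C2–C11(=C13H2)–C12(=O). The strategy rests on the homoallylic alcohol unit C13=C11–C2–C3(OH), which sits where the α-methylene-γ-lactone is trans-fused (C1/C2) to the ten-membered carbocycle C1–C10: it is the retron of a γ-selective allylation of a C3 aldehyde by a 3-(bromomethyl)butenolide.
2. Target ⇐ C4 1,3-dithiane (oxidative hydrolysis) ⇐ seco bromobutenolide aldehyde, by ring-closing CrCl2 Barbier (Nozaki–Hiyama–Kishi type) allylation across C2–C3.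
3. Seco aldehyde ⇐ ring-closing metathesis of the C1 2-(bromomethyl)acrylate ⇐ syn-selective (Z)-γ-(methoxymethoxy)allylboration of a C10 aldehyde (C10–C1 bond), then C10 isobutyrate.
4. C3 ⇐ DMF formylation of the C4 lithiodithiane; C4 aldehyde ⇐ ozonolysis of the vinyl group of (S)-β-citronellene; C9/C10 ⇐ SeO2 oxidation, Sharpless epoxidation and hydride opening, all run before sulfur enters, because the titanium–peroxide system would oxidise a dithiane.
5. Ring order: five-membered lactone first (step 14), ten-membered carbocycle second (step 17).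

Key step: step 17

Assumption (chemistry): (S)-3,7-dimethylocta-1,6-diene ((S)-β-citronellene, the dehydration product of (S)-citronellol) is taken as the commercial chiral-pool source of C5; its terminal vinyl carbon is lost as formaldehyde and C3 is put back from DMF.
Abbreviations: TBS = tert-butyldimethylsilyl, TES = triethylsilyl, MOM = methoxymethyl, Ipc = isopinocampheyl, DMAP = 4-(dimethylamino)pyridine, DCC = dicyclohexylcarbodiimide.

**Route**

Step 1
Reactants: 1 (S)-β-citronellene, (3S)-3,7-dimethylocta-1,6-diene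
Product: 2 (2E,6S)-2,6-dimethylocta-2,7-dien-1-ol
Conditions: SeO2 (0.1 equiv), t-BuOOH (2 equiv), salicylic acid (cat.), CH2Cl2, 0 °C → rt
Reagents that add atoms: tert-butyl hydroperoxide CC(C)(C)OO (terminal oxidant; its oxygen is passed on by catalytic SeO2)
Why: Riley-type allylic oxidation, in which SeO2 hydroxylates the (E)-methyl group of the electron-rich trisubstituted alkene by an ene reaction and [2,3]-sigmatropic shift, while the vinyl group and the C5 stereocentre should stay untouched.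

Step 2
Reactants: 2 (2E,6S)-2,6-dimethylocta-2,7-dien-1-ol
Product: 3 [(2S,3S)-2-methyl-3-[(3S)-3-methylpent-4-en-1-yl]oxiran-2-yl]methanol
Conditions: Ti(OiPr)4 (10 mol%), L-(+)-diethyl tartrate (12 mol%), t-BuOOH (2 equiv), 4 Å molecular sieves, CH2Cl2, −20 °C
Reagents that add atoms: tert-butyl hydroperoxide CC(C)(C)OO
Why: Sharpless asymmetric epoxidation, in which the L-(+)-tartrate complex delivers oxygen to the face that gives the (2S,3S)-epoxide (later C9 = R), and the isolated vinyl group is not epoxidised because it lacks the directing hydroxyl.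

Step 3
Reactants: 3 [(2S,3S)-2-methyl-3-[(3S)-3-methylpent-4-en-1-yl]oxiran-2-yl]methanol
Product: 4 (2R,6S)-2,6-dimethyloct-7-ene-1,2-diol
Conditions: LiAlH4, THF, 0 °C → rt
Reagents that add atoms: none
Why: Regioselective hydride opening of a 2,3-epoxy alcohol, in which hydride attacks the less substituted epoxide carbon (future C8) in an SN2 sense, so the C9–O bond is kept and the tertiary carbinol retains its configuration.

Step 4
Reactants: 4 (2R,6S)-2,6-dimethyloct-7-ene-1,2-diol
Product: 6 (2S,6R)-6,7-dihydroxy-2,6-dimethylheptanal, via secondary ozonide 5 (not isolated)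
Conditions: O3, CH2Cl2, −78 °C; then PPh3, −78 °C → rt; used crude
Reagents that add atoms: ozone O=[O+][O-]
Why: Ozonolysis with reductive work-up cuts the only remaining C=C bond to the C4 aldehyde, and it is chosen over osmium/periodate cleavage because periodate would also cleave the 1,2-diol.

Step 5
Reactants: 6 (2S,6R)-6,7-dihydroxy-2,6-dimethylheptanal
Product: 7 (2R,6S)-6-(1,3-dithian-2-yl)-2-methylheptane-1,2-diol
Conditions: HS(CH2)3SH (1.1 equiv), BF3·OEt2 (0.2 equiv), CH2Cl2, −20 → 0 °C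
Reagents that add atoms: propane-1,3-dithiol SCCCS
Why: Lewis acid-catalysed dithioacetalisation of an aldehyde is fast at low temperature, so the α-stereocentre C5 should not epimerise, and the free diol is inert.

Step 6
Reactants: 7 (2R,6S)-6-(1,3-dithian-2-yl)-2-methylheptane-1,2-diol
Product: 8 2-[(2S,6R)-6-methyl-6,7-bis(triethylsilyloxy)heptan-2-yl]-1,3-dithiane
Conditions: Et3SiOTf (2.5 equiv), 2,6-lutidine, CH2Cl2, −78 → 0 °C
Reagents that add atoms: triethylsilyl trifluoromethanesulfonate CC[Si](CC)(CC)OS(=O)(=O)C(F)(F)F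
Why: Silylation with a silyl triflate is reactive enough to cap the tertiary C9 hydroxyl as well as the primary C10 hydroxyl.

Step 7
Reactants: 8 2-[(2S,6R)-6-methyl-6,7-bis(triethylsilyloxy)heptan-2-yl]-1,3-dithiane
Product: 11 {2-[(2S,6R)-6-methyl-6,7-bis(triethylsilyloxy)heptan-2-yl]-1,3-dithian-2-yl}methanol, via 2-lithiodithiane 9 (not isolated), via dithiane-2-carbaldehyde 10 (not isolated)
Conditions: t-BuLi (1.1 equiv), THF/HMPA (10:1), −78 °C; DMF, −78 → 0 °C; then MeOH, NaBH4, 0 °C
Reagents that add atoms: N,N-dimethylformamide CN(C)C=O (supplies C3 and its oxygen)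
Why: Corey–Seebach umpolung, in which deprotonation of the 2-substituted 1,3-dithiane and formylation with DMF install C3, and borohydride reduction in the same flask stores it as the primary alcohol; C5 is β to the carbanion and is not epimerised.

Step 8
Reactants: 11 {2-[(2S,6R)-6-methyl-6,7-bis(triethylsilyloxy)heptan-2-yl]-1,3-dithian-2-yl}methanol
Product: 12 tert-butyl({2-[(2S,6R)-6-methyl-6,7-bis(triethylsilyloxy)heptan-2-yl]-1,3-dithian-2-yl}methoxy)dimethylsilane
Conditions: TBSOTf, 2,6-lutidine, CH2Cl2, −78 → 0 °C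
Reagents that add atoms: tert-butyldimethylsilyl trifluoromethanesulfonate CC(C)(C)[Si](C)(C)OS(=O)(=O)C(F)(F)F
Why: Silyl triflate silylation of the hindered neopentyl-type C3 alcohol gives a TBS ether that is more robust than the primary TES ether at C10, which sets up the next step.

Step 9
Reactants: 12 tert-butyl({2-[(2S,6R)-6-methyl-6,7-bis(triethylsilyloxy)heptan-2-yl]-1,3-dithian-2-yl}methoxy)dimethylsilane
Product: 13 (2R,6S)-6-[2-(tert-butyldimethylsilyloxymethyl)-1,3-dithian-2-yl]-2-methyl-2-(triethylsilyloxy)heptanal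
Conditions: (COCl)2 (4 equiv), DMSO (8 equiv), CH2Cl2, −78 → −35 °C; then Et3N, −78 °C → rt
Reagents that add atoms: none
Why: Swern oxidation applied directly to a primary triethylsilyl ether, in which the activated sulfoxide cleaves the most labile Si–O bond (C10) and oxidises that carbon to the aldehyde, while the tertiary TES ether, the TBS ether and the dithiane should persist and the product has no α-hydrogen to lose.

Step 10
Reactants: 13 (2R,6S)-6-[2-(tert-butyldimethylsilyloxymethyl)-1,3-dithian-2-yl]-2-methyl-2-(triethylsilyloxy)heptanal; 14 allyl methoxymethyl ether, 3-(methoxymethoxy)prop-1-ene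
Product: 16 (3R,4S,5R,9S)-9-[2-(tert-butyldimethylsilyloxymethyl)-1,3-dithian-2-yl]-3-(methoxymethoxy)-5-methyl-5-(triethylsilyloxy)dec-1-en-4-ol, via bis(isopinocampheyl)borinate ester 15 (not isolated)
Conditions: 14, sec-BuLi, THF, −78 °C; (−)-Ipc2BOMe [from (+)-α-pinene]; BF3·OEt2; then 13, −78 °C; HOCH2CH2NH2, rt (non-oxidative work-up, which spares the dithiane)
Reagents that add atoms: none
Why: Reagent-controlled γ-alkoxyallylboration through a Zimmerman–Traxler chair, in which the (Z)-γ-(methoxymethoxy)allyl unit gives the syn C10/C1 relationship and the isopinocampheyl groups from (+)-α-pinene direct attack to the si face of the aldehyde (C10 S, C1 R), which is also the Felkin–Anh sense (C9–O/C10–O anti) of the α-silyloxy aldehyde.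

Step 11
Reactants: 16 (3R,4S,5R,9S)-9-[2-(tert-butyldimethylsilyloxymethyl)-1,3-dithian-2-yl]-3-(methoxymethoxy)-5-methyl-5-(triethylsilyloxy)dec-1-en-4-ol; 17 isobutyryl chloride
Product: 18 (3R,4S,5R,9S)-9-[2-(tert-butyldimethylsilyloxymethyl)-1,3-dithian-2-yl]-3-(methoxymethoxy)-5-methyl-5-(triethylsilyloxy)dec-1-en-4-yl 2-methylpropanoate
Conditions: 17, pyridine, DMAP (cat.), CH2Cl2, 0 → 40 °C
Reagents that add atoms: none
Why: DMAP-catalysed acylation of the only free hydroxyl, the hindered secondary C10–OH, with an acid chloride.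

Step 12
Reactants: 18 (3R,4S,5R,9S)-9-[2-(tert-butyldimethylsilyloxymethyl)-1,3-dithian-2-yl]-3-(methoxymethoxy)-5-methyl-5-(triethylsilyloxy)dec-1-en-4-yl 2-methylpropanoate
Product: 19 (3R,4S,5R,9S)-9-[2-(tert-butyldimethylsilyloxymethyl)-1,3-dithian-2-yl]-3-hydroxy-5-methyl-5-(triethylsilyloxy)dec-1-en-4-yl 2-methylpropanoate
Conditions: Me2BBr (2.5 equiv), CH2Cl2, −78 °C; then THF/sat. aq. NaHCO3
Reagents that add atoms: none
Why: Lewis acid cleavage of the methoxymethyl acetal by a bromoborane at −78 °C, where the ester, both silyl ethers and the dithiane are expected to survive, followed by bicarbonate hydrolysis of the bromomethyl ether to the C1 alcohol.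

Step 13
Reactants: 19 (3R,4S,5R,9S)-9-[2-(tert-butyldimethylsilyloxymethyl)-1,3-dithian-2-yl]-3-hydroxy-5-methyl-5-(triethylsilyloxy)dec-1-en-4-yl 2-methylpropanoate; 20 2-(bromomethyl)acrylic acid
Product: 21 (3R,4S,5R,9S)-9-[2-(tert-butyldimethylsilyloxymethyl)-1,3-dithian-2-yl]-5-methyl-4-(2-methylpropanoyloxy)-5-(triethylsilyloxy)dec-1-en-3-yl 2-(bromomethyl)prop-2-enoate
Conditions: 20, DCC, DMAP (0.1 equiv), CH2Cl2, 0 °C
Reagents that add atoms: none
Why: Steglich carbodiimide esterification of the only free hydroxyl (C1–OH), run cold with little DMAP so that the allylic bromide is exposed to the nucleophilic catalyst only briefly.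

Step 14
Reactants: 21 (3R,4S,5R,9S)-9-[2-(tert-butyldimethylsilyloxymethyl)-1,3-dithian-2-yl]-5-methyl-4-(2-methylpropanoyloxy)-5-(triethylsilyloxy)dec-1-en-3-yl 2-(bromomethyl)prop-2-enoate
Product: 22 (1S,2R,6S)-1-[(2R)-4-(bromomethyl)-5-oxo-2,5-dihydrofuran-2-yl]-6-[2-(tert-butyldimethylsilyloxymethyl)-1,3-dithian-2-yl]-2-methyl-2-(triethylsilyloxy)heptyl 2-methylpropanoate
Conditions: second-generation Grubbs catalyst (H2IMes)(PCy3)Cl2Ru=CHPh (10 mol%), toluene (5 mM), 80 °C
Reagents that add atoms: none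
Why: Ring-closing metathesis, in which the ruthenium alkylidene initiates at the C2 vinyl group and closes the five-membered ring onto the 1,1-disubstituted acrylate with loss of ethene, a known route to 3-substituted 2(5H)-furanones that leaves C1 untouched.

Step 15
Reactants: 22 (1S,2R,6S)-1-[(2R)-4-(bromomethyl)-5-oxo-2,5-dihydrofuran-2-yl]-6-[2-(tert-butyldimethylsilyloxymethyl)-1,3-dithian-2-yl]-2-methyl-2-(triethylsilyloxy)heptyl 2-methylpropanoate
Product: 23 (1S,2R,6S)-1-[(2R)-4-(bromomethyl)-5-oxo-2,5-dihydrofuran-2-yl]-2-hydroxy-6-[2-(hydroxymethyl)-1,3-dithian-2-yl]-2-methylheptyl 2-methylpropanoate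
Conditions: HF·pyridine, THF, 0 °C → rt (no added pyridine)
Reagents that add atoms: none
Why: Acidic fluoride desilylation removes the primary TBS ether (C3) and the tertiary TES ether (C9) in one operation, and the acidic, amine-free medium should spare the allylic bromide, both esters and the dithiane.

Step 16
Reactants: 23 (1S,2R,6S)-1-[(2R)-4-(bromomethyl)-5-oxo-2,5-dihydrofuran-2-yl]-2-hydroxy-6-[2-(hydroxymethyl)-1,3-dithian-2-yl]-2-methylheptyl 2-methylpropanoate
Product: 24 (1S,2R,6S)-1-[(2R)-4-(bromomethyl)-5-oxo-2,5-dihydrofuran-2-yl]-6-(2-formyl-1,3-dithian-2-yl)-2-hydroxy-2-methylheptyl 2-methylpropanoate (seco bromobutenolide aldehyde)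
Conditions: Dess–Martin periodinane, NaHCO3, CH2Cl2, 0 °C → rt; used at once
Reagents that add atoms: none
Why: Dess–Martin oxidation under neutral, amine-free conditions converts the primary alcohol into the non-enolisable aldehyde, the tertiary alcohol cannot be oxidised, the sulfide sulfurs react far more slowly than the alcohol in dry dichloromethane, and the absence of base keeps the C9 hydroxyl from adding to the bromobutenolide in an SN2′ sense.

Step 17
Reactants: 24 (1S,2R,6S)-1-[(2R)-4-(bromomethyl)-5-oxo-2,5-dihydrofuran-2-yl]-6-(2-formyl-1,3-dithian-2-yl)-2-hydroxy-2-methylheptyl 2-methylpropanoate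
Product: 26 dithiane-masked macrocycle (1R,2S,3S,5S,9R,10S): ten-membered carbocycle C1–C10 trans-fused at C1/C2 to the 11(13)-methylene 12,1-lactone, C3–OH, C4 spiro-1,3-dithiane, C5–Me, C9(Me)OH, C10 O-isobutyrate, via allylchromium dichloride 25 (not isolated)
Conditions: CrCl2 (10 equiv), THF/DMF (degassed), rt, syringe-pump addition of 24 over 12 h (final 2 mM)
Reagents that add atoms: none
Why: Two equivalents of divalent chromium reduce the C13–Br bond of 24 to the allylchromium dichloride 25 (trivalent chromium), whose metal binds the C3 aldehyde oxygen and delivers the γ-carbon C2 through a six-membered chair, so that the C2–C3 bond forms while the ring double bond moves to C11=C13. The closest known reaction type is the chromium-mediated Nozaki–Hiyama–Kishi/Barbier allylation of aldehydes by 3-(bromomethyl)butenolides and by open-chain 2-(bromomethyl)acrylates, the latter also in ten-membered ring closures; the two features are joined here in one substrate. The ten-membered carbocycle closes by attack of nucleophilic C2 on the carbonyl carbon C3, whose oxygen stays outside the new ring (10-exo-trig), and it becomes trans-fused to the existing lactone. C2 is set by the C1 stereocentre, because the C10 branch blocks its own face of the flat butenolide to the chromium-bound chair and the seven-atom tether is long enough to bring the aldehyde to the open face (H1 and H2 anti), while C3 is set by the chair, in which the ring-locked allyl unit (C1 trans to C13) and an equatorial dithiane carbon give the anti C2/C3 relationship. The step needs γ- over α-attack and aldehyde over ester selectivity (both inherent to allylchromium reagents) and ring closure over oligomerisation (slow addition at high dilution); the aldehyde cannot enolise because C4 is the quaternary dithiane carbon, and the preformed lactone leaves the new C3 alkoxide no acyl group to attack.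

Step 18
Reactants: 26 dithiane-masked macrocycle (1R,2S,3S,5S,9R,10S)
Product: 27 target CNP0270933.1, (1R,2S,3S,5S,9R,10S)-3,9-dihydroxy-5,9-dimethyl-11(13)-methylene-4-oxo ten-membered 12,1-lactone 10-isobutyrate
Conditions: PhI(OCOCF3)2 (1.5 equiv), MeCN/H2O (9:1), NaHCO3, 0 °C
Reagents that add atoms: water O
Why: Oxidative dethioacetalisation with a hypervalent iodine reagent, in which S-activation, ring opening to the thionium ion and capture by water release the C4 ketone under mild conditions that should spare the α-methylene lactone, the ester and the C3 and C5 stereocentres.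

**Compound list**

1 | (S)-β-citronellene, (3S)-3,7-dimethylocta-1,6-diene | C=C[C@@H](C)CCC=C(C)C | starting material
2 | (2E,6S)-2,6-dimethylocta-2,7-dien-1-ol | C=C[C@@H](C)CC/C=C(\C)CO | intermediate
3 | [(2S,3S)-2-methyl-3-[(3S)-3-methylpent-4-en-1-yl]oxiran-2-yl]methanol | C=C[C@@H](C)CC[C@@H]1O[C@@]1(C)CO | intermediate
4 | (2R,6S)-2,6-dimethyloct-7-ene-1,2-diol | C=C[C@@H](C)CCC[C@@](C)(O)CO | intermediate
5 | (2R,6S)-2-methyl-6-(1,2,4-trioxolan-3-yl)heptane-1,2-diol (secondary ozonide, both configurations at the trioxolane carbon) | C1(OCOO1)[C@@H](C)CCC[C@@](C)(O)CO | intermediate (not isolated)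
6 | (2S,6R)-6,7-dihydroxy-2,6-dimethylheptanal | O=C[C@@H](C)CCC[C@@](C)(O)CO | intermediate
7 | (2R,6S)-6-(1,3-dithian-2-yl)-2-methylheptane-1,2-diol | C1CSC(SC1)[C@@H](C)CCC[C@@](C)(O)CO | intermediate
8 | 2-[(2S,6R)-6-methyl-6,7-bis(triethylsilyloxy)heptan-2-yl]-1,3-dithiane | C1CSC(SC1)[C@@H](C)CCC[C@@](C)(O[Si](CC)(CC)CC)CO[Si](CC)(CC)CC | intermediate
9 | 2-lithio-2-[(2S,6R)-6-methyl-6,7-bis(triethylsilyloxy)heptan-2-yl]-1,3-dithiane | [Li]C1(SCCCS1)[C@@H](C)CCC[C@@](C)(O[Si](CC)(CC)CC)CO[Si](CC)(CC)CC | intermediate (not isolated)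
10 | 2-[(2S,6R)-6-methyl-6,7-bis(triethylsilyloxy)heptan-2-yl]-1,3-dithiane-2-carbaldehyde | O=CC1(SCCCS1)[C@@H](C)CCC[C@@](C)(O[Si](CC)(CC)CC)CO[Si](CC)(CC)CC | intermediate (not isolated)
11 | {2-[(2S,6R)-6-methyl-6,7-bis(triethylsilyloxy)heptan-2-yl]-1,3-dithian-2-yl}methanol | OCC1(SCCCS1)[C@@H](C)CCC[C@@](C)(O[Si](CC)(CC)CC)CO[Si](CC)(CC)CC | intermediate
12 | tert-butyl({2-[(2S,6R)-6-methyl-6,7-bis(triethylsilyloxy)heptan-2-yl]-1,3-dithian-2-yl}methoxy)dimethylsilane | CC(C)(C)[Si](C)(C)OCC1(SCCCS1)[C@@H](C)CCC[C@@](C)(O[Si](CC)(CC)CC)CO[Si](CC)(CC)CC | intermediate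
13 | (2R,6S)-6-[2-(tert-butyldimethylsilyloxymethyl)-1,3-dithian-2-yl]-2-methyl-2-(triethylsilyloxy)heptanal | CC(C)(C)[Si](C)(C)OCC1(SCCCS1)[C@@H](C)CCC[C@@](C)(O[Si](CC)(CC)CC)C=O | intermediate
14 | allyl methoxymethyl ether, 3-(methoxymethoxy)prop-1-ene | C=CCOCOC | starting material
15 | bis(isopinocampheyl)borinate ester of 16 (O–B(Ipc)2 at C10) | CC(C)(C)[Si](C)(C)OCC1(SCCCS1)[C@@H](C)CCC[C@@](C)(O[Si](CC)(CC)CC)[C@@H](OB([C@@H]2C[C@@H]3C[C@H]([C@H]2C)C3(C)C)[C@@H]4C[C@@H]5C[C@H]([C@H]4C)C5(C)C)[C@H](OCOC)C=C | intermediate (not isolated)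
16 | (3R,4S,5R,9S)-9-[2-(tert-butyldimethylsilyloxymethyl)-1,3-dithian-2-yl]-3-(methoxymethoxy)-5-methyl-5-(triethylsilyloxy)dec-1-en-4-ol | CC(C)(C)[Si](C)(C)OCC1(SCCCS1)[C@@H](C)CCC[C@@](C)(O[Si](CC)(CC)CC)[C@@H](O)[C@H](OCOC)C=C | intermediate
17 | isobutyryl chloride, 2-methylpropanoyl chloride | CC(C)C(Cl)=O | starting material
18 | (3R,4S,5R,9S)-9-[2-(tert-butyldimethylsilyloxymethyl)-1,3-dithian-2-yl]-3-(methoxymethoxy)-5-methyl-5-(triethylsilyloxy)dec-1-en-4-yl 2-methylpropanoate | CC(C)(C)[Si](C)(C)OCC1(SCCCS1)[C@@H](C)CCC[C@@](C)(O[Si](CC)(CC)CC)[C@@H](OC(=O)C(C)C)[C@H](OCOC)C=C | intermediate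
19 | (3R,4S,5R,9S)-9-[2-(tert-butyldimethylsilyloxymethyl)-1,3-dithian-2-yl]-3-hydroxy-5-methyl-5-(triethylsilyloxy)dec-1-en-4-yl 2-methylpropanoate | CC(C)(C)[Si](C)(C)OCC1(SCCCS1)[C@@H](C)CCC[C@@](C)(O[Si](CC)(CC)CC)[C@@H](OC(=O)C(C)C)[C@H](O)C=C | intermediate
20 | 2-(bromomethyl)acrylic acid, 2-(bromomethyl)prop-2-enoic acid | C=C(CBr)C(=O)O | starting material
21 | (3R,4S,5R,9S)-9-[2-(tert-butyldimethylsilyloxymethyl)-1,3-dithian-2-yl]-5-methyl-4-(2-methylpropanoyloxy)-5-(triethylsilyloxy)dec-1-en-3-yl 2-(bromomethyl)prop-2-enoate | CC(C)(C)[Si](C)(C)OCC1(SCCCS1)[C@@H](C)CCC[C@@](C)(O[Si](CC)(CC)CC)[C@@H](OC(=O)C(C)C)[C@H](OC(=O)C(=C)CBr)C=C | intermediate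
22 | (1S,2R,6S)-1-[(2R)-4-(bromomethyl)-5-oxo-2,5-dihydrofuran-2-yl]-6-[2-(tert-butyldimethylsilyloxymethyl)-1,3-dithian-2-yl]-2-methyl-2-(triethylsilyloxy)heptyl 2-methylpropanoate | CC(C)(C)[Si](C)(C)OCC1(SCCCS1)[C@@H](C)CCC[C@@](C)(O[Si](CC)(CC)CC)[C@@H](OC(=O)C(C)C)[C@@H]2OC(=O)C(CBr)=C2 | intermediate
23 | (1S,2R,6S)-1-[(2R)-4-(bromomethyl)-5-oxo-2,5-dihydrofuran-2-yl]-2-hydroxy-6-[2-(hydroxymethyl)-1,3-dithian-2-yl]-2-methylheptyl 2-methylpropanoate | OCC1(SCCCS1)[C@@H](C)CCC[C@@](C)(O)[C@@H](OC(=O)C(C)C)[C@@H]2OC(=O)C(CBr)=C2 | intermediate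
24 | (1S,2R,6S)-1-[(2R)-4-(bromomethyl)-5-oxo-2,5-dihydrofuran-2-yl]-6-(2-formyl-1,3-dithian-2-yl)-2-hydroxy-2-methylheptyl 2-methylpropanoate (seco aldehyde, key-step precursor) | O=CC1(SCCCS1)[C@@H](C)CCC[C@@](C)(O)[C@@H](OC(=O)C(C)C)[C@@H]2OC(=O)C(CBr)=C2 | intermediate
25 | allylchromium dichloride derived from 24 (CH2–CrCl2 in place of CH2Br) | O=CC1(SCCCS1)[C@@H](C)CCC[C@@](C)(O)[C@@H](OC(=O)C(C)C)[C@@H]2OC(=O)C(C[Cr](Cl)Cl)=C2 | intermediate (not isolated)
26 | dithiane-masked macrocycle (1R,2S,3S,5S,9R,10S): target with C4 as spiro-1,3-dithiane (key-step product) | C=C1C(=O)O[C@@H]2[C@@H]1[C@H](O)C3(SCCCS3)[C@@H](C)CCC[C@@](C)(O)[C@H]2OC(=O)C(C)C | intermediate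
27 | CNP0270933.1, (1R,2S,3S,5S,9R,10S)-3,9-dihydroxy-5,9-dimethyl-11(13)-methylene-4-oxo ten-membered 12,1-lactone 10-isobutyrate | C=C1C(=O)O[C@@H]2[C@@H]1[C@H](O)C(=O)[C@@H](C)CCC[C@@](C)(O)[C@H]2OC(=O)C(C)C | target

**Step count and risks**

Total step count: 18. Longest linear sequence: 18 steps (1 → 27).

The three steps most likely to fail:

Step 17 (key ring closure). The ten-membered closure may be slower than bimolecular coupling or than protonation of the allylchromium (loss of the bromide without C–C bond formation), or the chair may form on the C10-bearing face and give the cis ring fusion. The fallback makes the same C2–C3 bond by a closed-transition-state allylboration of an isolable nucleophile instead of a reductive Barbier reaction. It leaves the route at diol 23: palladium-catalysed borylation of the allylic bromide (B2pin2, Pd2(dba)3, zerovalent palladium, toluene, 50 °C) should give the pinacol allylboronate diol F1. Dess–Martin oxidation should give the allylboronate aldehyde F2, which can be handled because 2-alkoxycarbonyl allylboronates add to aldehydes only slowly without a catalyst. Sc(OTf)3-catalysed intramolecular allylboration under high dilution (toluene, 0 °C → rt) should give the O-boryl macrocycle F3 through the same chair, and aqueous triethanolamine work-up frees the C3 hydroxyl and rejoins the route at 26.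

Step 14 (ring-closing metathesis). The ruthenium carbene may be deactivated by the dithiane sulfur or by the allylic bromide, and closure onto the hindered, electron-poor 2-(bromomethyl)acrylate may stall. The fallback carries C13 as a silyl ether through the metathesis and introduces bromine afterwards. It leaves the route at 19: Steglich esterification with 2-{[tert-butyl(dimethyl)silyl]oxymethyl}prop-2-enoic acid gives the diene ester F4, ring-closing metathesis with the same catalyst gives the 3-(silyloxymethyl)butenolide F5, and HF·pyridine gives the triol F6. An Appel bromination at −40 °C (CBr4, PPh3), to which the neopentyl-type C3 alcohol and the tertiary C9 alcohol are inert, should convert only the allylic alcohol into the bromide and rejoins the route at 23.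

Step 18 (dithiane removal). Excess oxidant may cleave the new α-hydroxy ketone between C3 and C4, or the free C3 hydroxyl may take part at the thionium stage (hydride shift, acyloin transposition), and the acid set free may epimerise C5. The fallback masks the carbinols and removes the dithiane by alkylation instead of oxidation. It leaves the route at 26: Et3SiOTf and 2,6-lutidine give the bis(triethylsilyl) ether F7, alkylative hydrolysis (MeI, CaCO3, MeCN/H2O, 40 °C) gives the protected ketone F8, and HF·pyridine gives 27.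

Further compounds
F1 | step 17 | (1S,2R,6S)-2-hydroxy-6-[2-(hydroxymethyl)-1,3-dithian-2-yl]-2-methyl-1-{(2R)-5-oxo-4-[(4,4,5,5-tetramethyl-1,3,2-dioxaborolan-2-yl)methyl]-2,5-dihydrofuran-2-yl}heptyl 2-methylpropanoate | OCC1(SCCCS1)[C@@H](C)CCC[C@@](C)(O)[C@@H](OC(=O)C(C)C)[C@@H]2OC(=O)C(CB3OC(C)(C)C(C)(C)O3)=C2
F2 | step 17 | (1S,2R,6S)-6-(2-formyl-1,3-dithian-2-yl)-2-hydroxy-2-methyl-1-{(2R)-5-oxo-4-[(4,4,5,5-tetramethyl-1,3,2-dioxaborolan-2-yl)methyl]-2,5-dihydrofuran-2-yl}heptyl 2-methylpropanoate | O=CC1(SCCCS1)[C@@H](C)CCC[C@@](C)(O)[C@@H](OC(=O)C(C)C)[C@@H]2OC(=O)C(CB3OC(C)(C)C(C)(C)O3)=C2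
F3 | step 17 | 3-O-(4,4,5,5-tetramethyl-1,3,2-dioxaborolan-2-yl) derivative of 26 | C=C1C(=O)O[C@@H]2[C@@H]1[C@H](OB3OC(C)(C)C(C)(C)O3)C4(SCCCS4)[C@@H](C)CCC[C@@](C)(O)[C@H]2OC(=O)C(C)C
F4 | step 14 | (3R,4S,5R,9S)-9-[2-(tert-butyldimethylsilyloxymethyl)-1,3-dithian-2-yl]-5-methyl-4-(2-methylpropanoyloxy)-5-(triethylsilyloxy)dec-1-en-3-yl 2-(tert-butyldimethylsilyloxymethyl)prop-2-enoate | CC(C)(C)[Si](C)(C)OCC1(SCCCS1)[C@@H](C)CCC[C@@](C)(O[Si](CC)(CC)CC)[C@@H](OC(=O)C(C)C)[C@H](OC(=O)C(=C)CO[Si](C)(C)C(C)(C)C)C=C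
F5 | step 14 | (1S,2R,6S)-6-[2-(tert-butyldimethylsilyloxymethyl)-1,3-dithian-2-yl]-1-[(2R)-4-(tert-butyldimethylsilyloxymethyl)-5-oxo-2,5-dihydrofuran-2-yl]-2-methyl-2-(triethylsilyloxy)heptyl 2-methylpropanoate | CC(C)(C)[Si](C)(C)OCC1(SCCCS1)[C@@H](C)CCC[C@@](C)(O[Si](CC)(CC)CC)[C@@H](OC(=O)C(C)C)[C@@H]2OC(=O)C(CO[Si](C)(C)C(C)(C)C)=C2
F6 | step 14 | (1S,2R,6S)-2-hydroxy-1-[(2R)-4-(hydroxymethyl)-5-oxo-2,5-dihydrofuran-2-yl]-6-[2-(hydroxymethyl)-1,3-dithian-2-yl]-2-methylheptyl 2-methylpropanoate | OCC1(SCCCS1)[C@@H](C)CCC[C@@](C)(O)[C@@H](OC(=O)C(C)C)[C@@H]2OC(=O)C(CO)=C2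
F7 | step 18 | 3,9-bis-O-(triethylsilyl) derivative of 26 | C=C1C(=O)O[C@@H]2[C@@H]1[C@H](O[Si](CC)(CC)CC)C3(SCCCS3)[C@@H](C)CCC[C@@](C)(O[Si](CC)(CC)CC)[C@H]2OC(=O)C(C)C
F8 | step 18 | 3,9-bis-O-(triethylsilyl) derivative of 27 | C=C1C(=O)O[C@@H]2[C@@H]1[C@H](O[Si](CC)(CC)CC)C(=O)[C@@H](C)CCC[C@@](C)(O[Si](CC)(CC)CC)[C@H]2OC(=O)C(C)C
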